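## Structural features

The target is a flavonol, 3,5-dihydroxy-2-(3-hydroxy-4-methoxyphenyl)-7-methoxy-6,8-diprenyl-4H-chromen-4-one (C27H30O7). Its benzo ring (ring A) is fused to the 4-pyranone (ring C) through C4a–C8a, and the 3-hydroxy-4-methoxyphenyl ring (ring B) is attached at C2. Ring A is fully substituted: 5-OH, 6-prenyl, 7-OMe and 8-prenyl, with C8a bearing O1 and C4a bearing the C4 carbonyl. There is no stereocentre and no stereogenic double bond, since each prenyl terminus carries two methyl groups, so the problem is one of regiochemistry and functional-group tolerance only. The fragile groups are the two prenyl alkenes and the 3-hydroxy-4-pyranone. The prenyl groups sit ortho to phenolic oxygen; they close to chromans under acid and are attacked by electrophilic oxidants, halogens and hydrogenation catalysts. The 3-hydroxy-4-pyranone is degraded by base when oxygen is present. The real difficulty is twofold: arranging the substituents of ring A without regiochemical ambiguity, and introducing the C3 oxygen without an oxidant that would touch the prenyl groups. The key step uses the fact that removing C2, C3 and C4 leaves ring A as a mirror-symmetric resorcinol. Its only unsubstituted ring carbon is the future C4a, and its two hydroxyls (future O1 and 5-OH) are equivalent, so C-acylation and ring closure can each occur in only one way. The C3 oxygen arrives at the correct oxidation level with the three-carbon partner.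

## Logic of the disconnections

18 ⇒ 17. The two acyl–oxygen bonds at O3 and O3' are cut. Both hydroxyls carry the same ester, so one mild basic methanolysis ends the synthesis without acid, oxidant or hydrogenation. The cut does not simplify the skeleton; it makes the preceding step possible. The forward step must be run without oxygen, because the liberated flavonolate is oxidised in air.

17 ⇒ 6 + 14. The bonds C4–C4a and O1–C2 are cut, opening ring C. This divides the tricycle into two monocyclic pieces of similar size and places the C3 oxygen in 14, so no late oxidation is needed. 6 is symmetric with one free ring carbon, so regiochemistry is not an issue. The forward step must acylate at carbon and not end at oxygen, must close to the chromone and not the coumarin, and must spare two ortho-prenyl phenol units above 200 °C.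

14 ⇒ 13 ⇒ 12. The C3–O bond is cut (carbenoid insertion into a carboxylic acid O–H bond), then the C=N2 unit (diazo transfer). This reduces the α-acyloxy keto ester to a plain β-keto ester. The forward steps demand dry conditions so that the acid, not water, is inserted.

12 ⇒ 8 + 9. The bond between the aroyl carbon and the methylene (future C2–C3) is cut, giving an activated benzoic acid and a malonate half ester. The forward step is a decarboxylative C-acylation that must leave the aryl ester intact.

8 ⇒ 7. The aryl O–acyl bond is cut. The ring B phenol is masked first, with the same group that will sit on O3, so that it is carried through and removed in the last step. The forward step must acylate the phenol in the presence of the carboxylic acid.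

6 ⇒ 4. A carboxyl carbon is restored at the free ring position (aryl–CO2Me bond). The ester blocks the carbon between the two hydroxyls during prenylation and chelates the flanking hydroxyls during methylation. The forward step is ester cleavage with loss of CO2 under conditions that spare prenyl groups.

4 ⇒ 3. The O–CH3 bond at the oxygen para to the ester is cut. The forward step must methylate the one hydroxyl that is not hydrogen-bonded, at oxygen and not at carbon.

3 ⇒ 1 + 2. The two aryl–CH2 bonds are cut. Both building blocks are purchasable. The forward step must alkylate at carbon and stop after two prenyl groups.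

## Other disconnections considered

Alternative 1: The cut is at the aryl–CH2 bonds at C6 and C8 of a preformed flavone. Forward, diosmetin A1 would be converted into its 3'-O-MOM 5,7-bis(allyl) ether A2. Heating A2 near 200 °C would move both allyl groups by aromatic Claisen rearrangement to give A3: the 7-O-allyl to C8 and the 5-O-allyl to C6, or, if C6 is taken first, the other allyl reaches C8 by a Claisen–Cope sequence.
- In favour: rings A, B and C and the ring B oxygen pattern are bought; the sigmatropic shifts are intramolecular and cannot over-alkylate.
- Against: A3 still lacks most of what is hard. Each allyl group must be extended to prenyl by double cross-metathesis. O7 must be methylated between two ortho substituents. The C3 hydroxyl must be introduced by oxidising a flavone that by then carries two oxidisable alkenes, or earlier at the cost of more protection. Selective 3'-O-protection of A1 beside the more acidic 7-OH is not trivial. MOM removal needs acid next to an ortho-prenyl phenol.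
- Comparison: on structure the alternative is the better plan in that no ring has to be built, and it is the equal of the chosen plan in ring A regiocontrol. On mechanism both key steps are thermal near 200 °C; an ortho-allyl phenol is less prone to cyclise than an ortho-prenyl phenol, a point for the alternative. On step economy the chosen plan should be shorter, because it delivers C3–O with the building block, whereas the alternative needs about four or five further operations after A3.

Alternative 2: The cut runs through ring A at C5–C6, C7–C8 and C4a–C5. Forward, cyclobutenone A4 would be heated with alkynyl ether A5. Electrocyclic opening to a vinylketene, [2+2] cycloaddition with the ynol ether, four-electron ring opening and six-electron closure would give phenol A6, which on desilylation is 6.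
- In favour: every substituent of ring A is placed by the connectivity of the two partners, so C- versus O-alkylation and over-alkylation do not arise; the medium is neutral.
- Against: A4 and A5 each need several steps. The skipped enyne ether A5 can isomerise. The vinylketene can be intercepted by a prenyl alkene. The sequence ends at 6, so ring C must still be closed by the chosen key step.
- Comparison: on structure and regiocontrol the alternative is better than step 1 of the chosen route. On mechanism it trades a phenoxide alkylation for a pericyclic cascade of comparable reliability. On step economy it is clearly worse, since 6 is reached in three steps from 1 in the chosen plan.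

Alternative 3: The cut is at C4a–C4, C4–C3 and O1–C2, with C4 coming from carbon monoxide. Forward, iodoresorcinol A7, carbon monoxide A8 and arylacetylene A9 would combine under PdCl2(PPh3)2 in a secondary amine: oxidative addition, CO insertion, alkynylation to an ynone and 6-endo oxa-Michael closure to flavone A10.
- In favour: three bonds and one ring form well below 100 °C, so the prenyl groups are not thermally stressed. The symmetric ring A logic is the same as in the chosen plan.
- Against: A7 must come from electrophilic iodination of 6, where iodine can instead trigger iodoetherification of an ortho-prenyl phenol. The 5-exo closure to an aurone competes. A10 has no oxygen at C3, so a late C3 hydroxylation in the presence of two prenyl groups and a free 5-OH is needed, followed by an acidic MOM cleavage.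
- Comparison: on mechanism and mildness the alternative is better, and it forms one more bond in the key step. On structure the two plans are equal in their use of the symmetric resorcinol. On step economy and oxidation-state economy the chosen plan is superior, because 17 already carries the C3 oxygen.

Key step: step 8

Remark on the chemistry: mapping 6, 14 and 17 atom by atom onto 18 is self-consistent, so no structure needs correction. The ring C–H of 6 becomes C4a, and the ester carbonyl, the oxygenated methine and the aryl ketone of 14 become C4, C3 and C2. 14 is used as the racemate because its only stereocentre becomes sp2 in ring C. Pivalates are kept on O3 and O3' because their bulk resists acyl transfer to the resorcinol hydroxyls at high temperature.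

## Route

Step 1
Reactants: 1 methyl 2,4,6-trihydroxybenzoate; 2 1-bromo-3-methylbut-2-ene (prenyl bromide)
Product: 3 methyl 2,4,6-trihydroxy-3,5-bis(3-methylbut-2-en-1-yl)benzoate
Conditions: 2 (2.1 equiv), KOH (10% aq, 3 equiv), 0 °C, Ar; then cold 1 M HCl
Reagents that add atoms: none
Why: C-alkylation of an ambident phloroglucinol phenoxide, the standard C-prenylation of acylphloroglucinols: in water the oxygens are hydrogen-bonded, so the allylic bromide is attacked by ring carbons C3 and C5, each flanked by two oxygens, while the ester blocks the third carbon and survives cold dilute alkali.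

Step 2
Reactants: 3 methyl 2,4,6-trihydroxy-3,5-bis(3-methylbut-2-en-1-yl)benzoate
Product: 4 methyl 2,6-dihydroxy-4-methoxy-3,5-bis(3-methylbut-2-en-1-yl)benzoate
Conditions: Me2SO4 (1.05 equiv), K2CO3 (1.1 equiv), acetone, 0 °C to rt
Reagents that add atoms: dimethyl sulfate, COS(=O)(=O)OC
Why: Williamson O-methylation under mono-deprotonation: the 4-OH, para to the ester and not hydrogen-bonded, is the most acidic, whereas the 2- and 6-OH are held by the ester; the hard electrophile with a weak base favours O- over C-methylation.

Step 3
Reactants: 4 methyl 2,6-dihydroxy-4-methoxy-3,5-bis(3-methylbut-2-en-1-yl)benzoate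
Product: 6 5-methoxy-4,6-bis(3-methylbut-2-en-1-yl)benzene-1,3-diol, via carboxylic acid 5 (not isolated)
Conditions: KOH (8 equiv), MeOH–H2O (1:1, degassed), reflux, Ar; then AcOH to pH 5, 50 °C
Reagents that add atoms: none
Why: Saponification of the salicylate ester followed by protodecarboxylation of the electron-rich 2,6-dihydroxybenzoic acid, which loses CO2 by ipso-protonation at weakly acidic pH; prenyl groups and the aryl methyl ether are inert to alkali and to warm dilute acetic acid, and oxygen is excluded because the product is an electron-rich resorcinol.

Step 4
Reactants: 7 3-hydroxy-4-methoxybenzoic acid (isovanillic acid)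
Product: 8 4-methoxy-3-(pivaloyloxy)benzoic acid
Conditions: PivCl (1.3 equiv), NaOH (2 M aq, 2.5 equiv), THF, 0 °C; then 1 M HCl
Reagents that add atoms: pivaloyl chloride, CC(C)(C)C(Cl)=O
Why: Schotten–Baumann acylation: the phenoxide of the dianion is far more nucleophilic than the carboxylate, and any mixed anhydride formed at the carboxylate is hydrolysed in the aqueous base, so acidification should return the free acid with only the phenol acylated.

Step 5
Reactants: 8 4-methoxy-3-(pivaloyloxy)benzoic acid; 9 potassium 3-methoxy-3-oxopropanoate (potassium methyl malonate)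
Product: 12 methyl 3-[4-methoxy-3-(pivaloyloxy)phenyl]-3-oxopropanoate, via acyl imidazolide 10 (not isolated), via acylmalonic half ester 11 (not isolated)
Conditions: CDI (1.1 equiv), THF, rt; then 9 (2 equiv), MgCl2 (2 equiv), Et3N (3 equiv), MeCN, rt; then 1 M HCl
Reagents that add atoms: none
Why: Masamune–Brooks homologation: the acyl imidazolide C-acylates the magnesium enolate of the malonate half ester, and the acylmalonate loses CO2 on acidification; the neutral, room-temperature conditions leave the hindered aryl pivalate untouched.

Step 6
Reactants: 12 methyl 3-[4-methoxy-3-(pivaloyloxy)phenyl]-3-oxopropanoate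
Product: 13 methyl 2-diazo-3-[4-methoxy-3-(pivaloyloxy)phenyl]-3-oxopropanoate
Conditions: 4-acetamidobenzenesulfonyl azide (1.2 equiv), Et3N (1.5 equiv), MeCN, 0 °C to rt
Reagents that add atoms: 4-acetamidobenzenesulfonyl azide, CC(=O)Nc1ccc(S(=O)(=O)N=[N+]=[N-])cc1
Why: Regitz diazo transfer to the doubly activated methylene of a β-keto ester, which runs under mild amine base and does not affect the aryl ester.

Step 7
Reactants: 13 methyl 2-diazo-3-[4-methoxy-3-(pivaloyloxy)phenyl]-3-oxopropanoate
Product: 14 methyl 3-[4-methoxy-3-(pivaloyloxy)phenyl]-3-oxo-2-(pivaloyloxy)propanoate (racemic)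
Conditions: Rh2(OAc)4 (1 mol %), PivOH (3 equiv), 1,2-dichloroethane (dry), 60 °C
Reagents that add atoms: pivalic acid, CC(C)(C)C(=O)O
Why: Rh2(OAc)4 turns the diazo compound into a rhodium carbenoid that inserts into the O–H bond of pivalic acid (oxonium ylide, then proton transfer), an established route to α-acyloxy β-keto esters; excess acid and dry solvent suppress water insertion and carbene dimerisation, and the new stereocentre forms as a racemate that is erased in step 8.

Step 8
Reactants: 6 5-methoxy-4,6-bis(3-methylbut-2-en-1-yl)benzene-1,3-diol; 14 methyl 3-[4-methoxy-3-(pivaloyloxy)phenyl]-3-oxo-2-(pivaloyloxy)propanoate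
Product: 17 5-hydroxy-7-methoxy-2-[4-methoxy-3-(pivaloyloxy)phenyl]-6,8-bis(3-methylbut-2-en-1-yl)-4-oxo-4H-chromen-3-yl pivalate, via aroylketene 15 (not isolated), via diketone 16 (not isolated)
Conditions: 14 (1.3 equiv), Ph2O, 230 °C (microwave, open vessel, Ar stream), 10–15 min
Reagents that add atoms: none
Why: Mentzer thermal chromone synthesis: on heating, 14 eliminates methanol to give aroylketene 15 (direct transesterification by the phenol leads into the same manifold). 15 acylates 6 at its only unsubstituted ring carbon, or at oxygen to give an aryl ester that reverts to 15 at this temperature, so material should funnel to diketone 16, which is held by hydrogen bonds from both flanking hydroxyls; this forms C4–C4a. One of the two equivalent ortho-hydroxyls then adds to the ring B aryl ketone in a 6-exo-trig hemiketalisation and water is lost to give the aromatic 4-pyranone; this forms O1–C2 and closes ring C. The closest known reaction type is the thermal condensation of phloroglucinol with aroylacetates and with α-acyloxy aroylacetates to 5-hydroxyflavones and their 3-acyloxy analogues. No stereocentre is created, and the racemic centre of 14 becomes the sp2 carbon C3. Site selectivity needs no control because 6 has a single free carbon and two equivalent hydroxyls; chromone rather than coumarin formation is secured by the absence of acid, under which the arene would attack the ketone instead (Pechmann mode). The bulky pivalates resist acyl migration to the resorcinol hydroxyls, and the neutral medium, the short heating period and the argon stream that removes methanol and water are chosen to limit cyclisation of an ortho-prenyl phenol to a chroman.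

Step 9
Reactants: 17 5-hydroxy-7-methoxy-2-[4-methoxy-3-(pivaloyloxy)phenyl]-6,8-bis(3-methylbut-2-en-1-yl)-4-oxo-4H-chromen-3-yl pivalate
Product: 18 3,5-dihydroxy-2-(3-hydroxy-4-methoxyphenyl)-7-methoxy-6,8-bis(3-methylbut-2-en-1-yl)-4H-chromen-4-one (target)
Conditions: K2CO3 (3 equiv), MeOH (degassed), rt to 40 °C, Ar; then aq NH4Cl
Reagents that add atoms: none
Why: Base-mediated transesterification (methanolysis): the enol pivalate at O3 is an activated ester and the aryl pivalate at O3' is cleaved somewhat more slowly, both as methyl pivalate; methyl ethers, prenyl groups and the chelated 5-OH are inert, and oxygen is excluded because flavonolates are oxidised in air.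

## Compound list

1 | methyl 2,4,6-trihydroxybenzoate | COC(=O)c1c(O)cc(O)cc1O | starting material
2 | 1-bromo-3-methylbut-2-ene (prenyl bromide) | CC(C)=CCBr | starting material
3 | methyl 2,4,6-trihydroxy-3,5-bis(3-methylbut-2-en-1-yl)benzoate | COC(=O)c1c(O)c(CC=C(C)C)c(O)c(CC=C(C)C)c1O | intermediate
4 | methyl 2,6-dihydroxy-4-methoxy-3,5-bis(3-methylbut-2-en-1-yl)benzoate | COC(=O)c1c(O)c(CC=C(C)C)c(OC)c(CC=C(C)C)c1O | intermediate
5 | 2,6-dihydroxy-4-methoxy-3,5-bis(3-methylbut-2-en-1-yl)benzoic acid (potassium salt in the flask) | OC(=O)c1c(O)c(CC=C(C)C)c(OC)c(CC=C(C)C)c1O | intermediate (not isolated)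
6 | 5-methoxy-4,6-bis(3-methylbut-2-en-1-yl)benzene-1,3-diol | COc1c(CC=C(C)C)c(O)cc(O)c1CC=C(C)C | intermediate
7 | 3-hydroxy-4-methoxybenzoic acid (isovanillic acid) | COc1ccc(C(=O)O)cc1O | starting material
8 | 4-methoxy-3-(pivaloyloxy)benzoic acid | COc1ccc(C(=O)O)cc1OC(=O)C(C)(C)C | intermediate
9 | potassium 3-methoxy-3-oxopropanoate (potassium methyl malonate) | COC(=O)CC(=O)[O-].[K+] | starting material
10 | 5-(1H-imidazole-1-carbonyl)-2-methoxyphenyl pivalate | COc1ccc(C(=O)n2ccnc2)cc1OC(=O)C(C)(C)C | intermediate (not isolated)
11 | 3-methoxy-2-[4-methoxy-3-(pivaloyloxy)benzoyl]-3-oxopropanoic acid (racemic; magnesium chelate in the flask) | COC(=O)C(C(=O)O)C(=O)c1ccc(OC)c(OC(=O)C(C)(C)C)c1 | intermediate (not isolated)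
12 | methyl 3-[4-methoxy-3-(pivaloyloxy)phenyl]-3-oxopropanoate | COC(=O)CC(=O)c1ccc(OC)c(OC(=O)C(C)(C)C)c1 | intermediate
13 | methyl 2-diazo-3-[4-methoxy-3-(pivaloyloxy)phenyl]-3-oxopropanoate | COC(=O)C(=[N+]=[N-])C(=O)c1ccc(OC)c(OC(=O)C(C)(C)C)c1 | intermediate
14 | methyl 3-[4-methoxy-3-(pivaloyloxy)phenyl]-3-oxo-2-(pivaloyloxy)propanoate (racemic) | COC(=O)C(OC(=O)C(C)(C)C)C(=O)c1ccc(OC)c(OC(=O)C(C)(C)C)c1 | intermediate
15 | 2-methoxy-5-[3-oxo-2-(pivaloyloxy)prop-2-enoyl]phenyl pivalate (aroylketene) | O=C=C(OC(=O)C(C)(C)C)C(=O)c1ccc(OC)c(OC(=O)C(C)(C)C)c1 | intermediate (not isolated)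
16 | 1-[2,6-dihydroxy-4-methoxy-3,5-bis(3-methylbut-2-en-1-yl)phenyl]-3-[4-methoxy-3-(pivaloyloxy)phenyl]-1,3-dioxopropan-2-yl pivalate (racemic) | COc1ccc(C(=O)C(OC(=O)C(C)(C)C)C(=O)c2c(O)c(CC=C(C)C)c(OC)c(CC=C(C)C)c2O)cc1OC(=O)C(C)(C)C | intermediate (not isolated)
17 | 5-hydroxy-7-methoxy-2-[4-methoxy-3-(pivaloyloxy)phenyl]-6,8-bis(3-methylbut-2-en-1-yl)-4-oxo-4H-chromen-3-yl pivalate | COc1ccc(-c2oc3c(CC=C(C)C)c(OC)c(CC=C(C)C)c(O)c3c(=O)c2OC(=O)C(C)(C)C)cc1OC(=O)C(C)(C)C | intermediate
18 | 3,5-dihydroxy-2-(3-hydroxy-4-methoxyphenyl)-7-methoxy-6,8-bis(3-methylbut-2-en-1-yl)-4H-chromen-4-one | COc1ccc(-c2oc3c(CC=C(C)C)c(OC)c(CC=C(C)C)c(O)c3c(=O)c2O)cc1O | target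

## Step count and risks

Total: 9 steps. Longest linear sequence: 6 steps (7 → 8 → 12 → 13 → 14 → 17 → 18, steps 4 to 9). The ring A branch has 5 steps (steps 1, 2, 3, 8, 9).

Least certain steps:

Step 8 (key step). Most likely to go wrong: thermal cyclisation of an ortho-prenyl phenol unit to a chroman before or after annulation, incomplete transfer of the acyl group from oxygen to carbon, and self-condensation of the ketene, because the annulation needs a temperature at which these processes also run. Fallback: the prenyl groups are introduced after the annulation. The fallback sets out from 14, which is condensed under the same thermal conditions with phloroglucinol F1, the best-tested phenol for this reaction, to give 5,7-dihydroxy-2-[4-methoxy-3-(pivaloyloxy)phenyl]-4-oxo-4H-chromen-3-yl pivalate F2. Allyl bromide and K2CO3 in DMF should give the 5,7-bis(allyl) ether F3. A double aromatic Claisen rearrangement near 200 °C should move both allyl groups to carbon and give the 6,8-diallyl-5,7-diol F4. Double cross-metathesis with 2-methylbut-2-ene and the second-generation Grubbs catalyst should give the 6,8-diprenyl-5,7-diol F5. Methylation of the non-chelated 7-OH with Me2SO4 and K2CO3 (1 equiv) returns to the route at 17.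

Step 1. Most likely to go wrong: over-alkylation to dearomatised geminal diprenyl dienones, O-alkylation and incomplete second alkylation, because each product phenoxide remains an ambident nucleophile. Fallback: each prenyl group is delivered by O-alkylation and sigmatropic shift. From 1, Pd(PPh3)4 and methyl 2-methylbut-3-en-2-yl carbonate should etherify the non-chelated 4-OH to give methyl 2,6-dihydroxy-4-[(2-methylbut-3-en-2-yl)oxy]benzoate F6. Heating in toluene or xylene should bring about the aromatic Claisen rearrangement to methyl 2,4,6-trihydroxy-3-(3-methylbut-2-en-1-yl)benzoate F7. A second etherification at the 4-OH should give methyl 2,6-dihydroxy-4-[(2-methylbut-3-en-2-yl)oxy]-3-(3-methylbut-2-en-1-yl)benzoate F8, and a second Claisen rearrangement to the remaining free ortho carbon returns to the route at 3.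

Step 2. Most likely to go wrong: methylation at a chelated hydroxyl or at a ring carbon, because the 4-OH lies between two prenyl groups and the ring is a fully substituted phloroglucinol. Fallback: the order of methylation and prenylation is reversed. From 1, Me2SO4 and K2CO3 should methylate the unhindered, non-chelated 4-OH to give methyl 2,6-dihydroxy-4-methoxybenzoate F9. C-diprenylation of F9 with 2 under the conditions of step 1 (C3 and C5 are each ortho to one phenoxide and para to the other) returns to the route at 4, bypassing 3.

Step 3. Most likely to go wrong: slow attack of hydroxide at the hindered, electron-rich ester carbonyl and oxidative degradation of the product during long heating in alkali. Fallback: the ester is cleaved at the methyl carbon instead of the carbonyl carbon. From 4, LiI in pyridine at reflux should remove the ester methyl group by SN2 displacement, and the resulting carboxylate (the salt of 5) should lose CO2 on mild acidification, returning to the route at 6. This fallback makes no new compound (entry F0).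

## Further compounds

F1 | step 8 | benzene-1,3,5-triol (phloroglucinol) | Oc1cc(O)cc(O)c1
F2 | step 8 | 5,7-dihydroxy-2-[4-methoxy-3-(pivaloyloxy)phenyl]-4-oxo-4H-chromen-3-yl pivalate | COc1ccc(-c2oc3cc(O)cc(O)c3c(=O)c2OC(=O)C(C)(C)C)cc1OC(=O)C(C)(C)C
F3 | step 8 | 5,7-bis(allyloxy)-2-[4-methoxy-3-(pivaloyloxy)phenyl]-4-oxo-4H-chromen-3-yl pivalate | COc1ccc(-c2oc3cc(OCC=C)cc(OCC=C)c3c(=O)c2OC(=O)C(C)(C)C)cc1OC(=O)C(C)(C)C
F4 | step 8 | 6,8-diallyl-5,7-dihydroxy-2-[4-methoxy-3-(pivaloyloxy)phenyl]-4-oxo-4H-chromen-3-yl pivalate | COc1ccc(-c2oc3c(CC=C)c(O)c(CC=C)c(O)c3c(=O)c2OC(=O)C(C)(C)C)cc1OC(=O)C(C)(C)C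
F5 | step 8 | 5,7-dihydroxy-2-[4-methoxy-3-(pivaloyloxy)phenyl]-6,8-bis(3-methylbut-2-en-1-yl)-4-oxo-4H-chromen-3-yl pivalate | COc1ccc(-c2oc3c(CC=C(C)C)c(O)c(CC=C(C)C)c(O)c3c(=O)c2OC(=O)C(C)(C)C)cc1OC(=O)C(C)(C)C
F6 | step 1 | methyl 2,6-dihydroxy-4-[(2-methylbut-3-en-2-yl)oxy]benzoate | COC(=O)c1c(O)cc(OC(C)(C)C=C)cc1O
F7 | step 1 | methyl 2,4,6-trihydroxy-3-(3-methylbut-2-en-1-yl)benzoate | COC(=O)c1c(O)cc(O)c(CC=C(C)C)c1O
F8 | step 1 | methyl 2,6-dihydroxy-4-[(2-methylbut-3-en-2-yl)oxy]-3-(3-methylbut-2-en-1-yl)benzoate | COC(=O)c1c(O)cc(OC(C)(C)C=C)c(CC=C(C)C)c1O
F9 | step 2 | methyl 2,6-dihydroxy-4-methoxybenzoate | COC(=O)c1c(O)cc(OC)cc1O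
F0 | step 3 | none | none
A1 | alternative 1 | 5,7-dihydroxy-2-(3-hydroxy-4-methoxyphenyl)-4H-chromen-4-one (diosmetin) | COc1ccc(-c2cc(=O)c3c(O)cc(O)cc3o2)cc1O
A2 | alternative 1 | 5,7-bis(allyloxy)-2-[4-methoxy-3-(methoxymethoxy)phenyl]-4H-chromen-4-one | COCOc1cc(-c2cc(=O)c3c(OCC=C)cc(OCC=C)cc3o2)ccc1OC
A3 | alternative 1 | 6,8-diallyl-5,7-dihydroxy-2-[4-methoxy-3-(methoxymethoxy)phenyl]-4H-chromen-4-one | COCOc1cc(-c2cc(=O)c3c(O)c(CC=C)c(O)c(CC=C)c3o2)ccc1OC
A4 | alternative 2 | 2-(3-methylbut-2-en-1-yl)-3-(triisopropylsilyloxy)cyclobut-2-en-1-one | O=C1CC(O[Si](C(C)C)(C(C)C)C(C)C)=C1CC=C(C)C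
A5 | alternative 2 | 1-methoxy-5-methylhex-4-en-1-yne | COC#CCC=C(C)C
A6 | alternative 2 | 3-methoxy-2,4-bis(3-methylbut-2-en-1-yl)-5-(triisopropylsilyloxy)phenol | COc1c(CC=C(C)C)c(O)cc(O[Si](C(C)C)(C(C)C)C(C)C)c1CC=C(C)C
A7 | alternative 3 | 2-iodo-5-methoxy-4,6-bis(3-methylbut-2-en-1-yl)benzene-1,3-diol | COc1c(CC=C(C)C)c(O)c(I)c(O)c1CC=C(C)C
A8 | alternative 3 | carbon monoxide | [C-]#[O+]
A9 | alternative 3 | 4-ethynyl-1-methoxy-2-(methoxymethoxy)benzene | COCOc1cc(C#C)ccc1OC
A10 | alternative 3 | 5-hydroxy-7-methoxy-2-[4-methoxy-3-(methoxymethoxy)phenyl]-6,8-bis(3-methylbut-2-en-1-yl)-4H-chromen-4-one | COCOc1cc(-c2cc(=O)c3c(O)c(CC=C(C)C)c(OC)c(CC=C(C)C)c3o2)ccc1OC
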